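Ring E is carried as a cyclitol and aromatised last. Its C1–O bond to ring D (C4, the carbon between the two oxygenated carbons) is made by SN2 at an sp3 carbon of a myo-inositol diketal; the carbon para to it is then oxidised. In the key step the resulting 4-O-aryl-2,3,5,6-tetrahydroxycyclohexanone (aryl = rings A–D as methyl ethers) is acetylated and loses its two β-acetoxy groups by E1cB in one pot, giving ring E as the triacetate. The step exploits the 1,2,3,5-oxygen pattern of ring E: carbonyl carbon becomes C4–O, the α-carbons C3–O and C5–O, the γ-carbon C1 keeps the aryl ether.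

Key step: step 12

Remarks on the chemistry (assumptions):
- Rings are lettered A–E from the 2,4,6-trioxygenated end. Cyclitol carbons keep myo-inositol numbering. Compounds 9–16 are racemic, with one enantiomer drawn.
- The eliminations are run on the acetylated ketone with weak base, not in hot mineral acid. A free 2-hydroxy-enone formed after a first dehydration equilibrates with a 1,2-dione, whose enolisation puts the γ-substituent β to a carbonyl; the parent 2-inosose is known to aromatise in acid to the 1,2,3,4-oxygen pattern for this reason, and here the aryloxy group would be expelled.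
- The relative configuration of precursor 14 is immaterial, since all five stereocentres vanish. It is set by inversion of an equatorial triflate on a conformationally mobile diketal chair, where the nucleophile enters along a lane lined only by axial hydrogens. An axial triflate held in a 1,3-acetal-bridged chair would force the nucleophile to eclipse two neighbouring axial alkoxy groups.

Step 1
Reactants: 1 4-bromo-2,6-dimethoxyphenol
Product: 2 2-(benzyloxy)-5-bromo-1,3-dimethoxybenzene
Conditions: BnBr, K2CO3, DMF, rt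
Reagents that add atoms: benzyl bromide, BrCc1ccccc1
Why: Williamson etherification of the phenoxide with a primary benzylic bromide masks the hydroxyl so that the bromide can serve as the electrophile in the iterative couplings.

Step 2
Reactants: 3 2,4,6-trimethoxyphenol; 2 2-(benzyloxy)-5-bromo-1,3-dimethoxybenzene
Product: 4 2-(benzyloxy)-1,3-dimethoxy-5-(2,4,6-trimethoxyphenoxy)benzene (A–B benzyl ether)
Conditions: CuI (10 mol%), picolinic acid (20 mol%), K3PO4, DMSO, 90 °C, Ar
Reagents that add atoms: none
Why: Ullmann-type diaryl ether coupling, in which the picolinate ligand on copper tolerates the doubly ortho-substituted phenoxide and the bromide sits between two ring hydrogens.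

Step 3
Reactants: 4 A–B benzyl ether
Product: 5 2,6-dimethoxy-4-(2,4,6-trimethoxyphenoxy)phenol (A–B phenol)
Conditions: H2 (1 atm), Pd/C, EtOAc–MeOH, rt
Reagents that add atoms: none
Why: Hydrogenolysis of the benzyl aryl ether frees the ring B phenol, while methyl and diaryl ethers are inert to these conditions.

Step 4
Reactants: 5 A–B phenol; 2 2-(benzyloxy)-5-bromo-1,3-dimethoxybenzene
Product: 6 2-(benzyloxy)-5-[2,6-dimethoxy-4-(2,4,6-trimethoxyphenoxy)phenoxy]-1,3-dimethoxybenzene (A–B–C benzyl ether)
Conditions: CuI (10 mol%), picolinic acid (20 mol%), K3PO4, DMSO, 90 °C, Ar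
Reagents that add atoms: none
Why: Second Ullmann-type coupling of the same kind as step 2, with the same steric and electronic situation at both partners.

Step 5
Reactants: 6 A–B–C benzyl ether
Product: 7 4-[2,6-dimethoxy-4-(2,4,6-trimethoxyphenoxy)phenoxy]-2,6-dimethoxyphenol (A–B–C phenol)
Conditions: H2 (1 atm), Pd/C, EtOAc–MeOH, rt
Reagents that add atoms: none
Why: Hydrogenolysis of the benzyl aryl ether as in step 3 frees the ring C phenol.

Step 6
Reactants: 8 myo-inositol
Product: 9 (±)-1,2:4,5-di-O-isopropylidene-myo-inositol (O1/O2 acetonide cis-fused, O4/O5 acetonide trans-fused, free 3-OH and 6-OH, which are para to each other)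
Conditions: 2,2-dimethoxypropane, TsOH·H2O (cat.), DMF, 100 °C; Et3N; crystallisation
Reagents that add atoms: 2,2-dimethoxypropane, COC(C)(C)OC
Why: Acid-catalysed transketalisation gives the vicinal bis-acetonides, from which the 1,2:4,5-isomer is separated by crystallisation; no stereocentre is touched and the meso hexol becomes a racemate.

Step 7
Reactants: 9 (±)-1,2:4,5-di-O-isopropylidene-myo-inositol
Product: 10 (±)-1,2:4,5-di-O-isopropylidene-3-O-trifluoromethanesulfonyl-myo-inositol (6-OH free)
Conditions: Tf2O (1.05 equiv), pyridine, CH2Cl2, −40 to −20 °C; used directly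
Reagents that add atoms: trifluoromethanesulfonic anhydride, O=S(=O)(OS(=O)(=O)C(F)(F)F)C(F)(F)F
Why: O-Sulfonylation with retention at the 3-OH, which is the hydroxyl of this diol that reacts first with acyl, silyl and alkyl electrophiles, the 6-OH being screened by both dioxolane rings.

Step 8
Reactants: 10 3-O-triflate; 1 4-bromo-2,6-dimethoxyphenol
Product: 11 (±)-3-O-(4-bromo-2,6-dimethoxyphenyl)-1,2:4,5-di-O-isopropylidene cyclitol with C3 inverted (chiro configuration: aryloxy trans to O2 and cis to O4; 6-OH free)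
Conditions: 1 (3 equiv), Cs2CO3, DMF, 0 °C to rt
Reagents that add atoms: none
Why: Williamson-type SN2 displacement of a secondary triflate by the cesium aryloxide inverts C3; the equatorial leaving group has no antiperiplanar hydrogen for E2 and the backside lane is flanked only by the axial hydrogens at C1 and C5.

Step 9
Reactants: 11 cyclitol-bound ring D bromide; 7 A–B–C phenol
Product: 12 (±)-3-O-(4-{4-[2,6-dimethoxy-4-(2,4,6-trimethoxyphenoxy)phenoxy]-2,6-dimethoxyphenoxy}-2,6-dimethoxyphenyl)-1,2:4,5-di-O-isopropylidene cyclitol (configuration of 11; 6-OH free)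
Conditions: CuI (20 mol%), picolinic acid (40 mol%), K3PO4, DMSO, 90 °C, Ar
Reagents that add atoms: none
Why: Ullmann-type diaryl ether coupling as in steps 2 and 4; phenoxides are arylated far faster than the hindered secondary 6-OH, and the ketals are stable to base.

Step 10
Reactants: 12 A–D aryl ether diketal alcohol
Product: 13 (±)-6-ketone of 12 (3-O-aryl-1,2:4,5-di-O-isopropylidene-inos-6-ose; carbonyl para to the aryloxy carbon)
Conditions: Dess–Martin periodinane, NaHCO3, CH2Cl2, rt
Reagents that add atoms: none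
Why: Dess–Martin oxidation of the secondary alcohol under buffered, non-basic conditions leaves ketals and electron-rich aryl ethers untouched and does not trigger β-elimination.

Step 11
Reactants: 13 diketal ketone
Product: 14 (±)-4-O-(A–D tetramer aryl)-2,3,5,6-tetrahydroxycyclohexanone (cyclohexanone numbering: 2-, 3- and 6-OH on one face, 4-aryloxy and 5-OH on the other)
Conditions: TFA–H2O (9:1), CH2Cl2, 0 °C to rt; toluene co-evaporation; used crude
Reagents that add atoms: none
Why: Acid-catalysed hydrolysis of both acetonides proceeds at room temperature, well below the conditions under which acid would dehydrate an inosose, and leaves every C–O bond of the ring in place.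

Step 12
Reactants: 14 4-O-aryl-tetrahydroxycyclohexanone
Product: 19 pentamer with ring E as 3,4,5-triacetoxyphenyl ether (rings A–D nona-O-methyl), via tetraacetate 15 (not isolated), via enone 16 (not isolated), via dienone 17 (not isolated), via phenol 18 (not isolated)
Conditions: Ac2O, pyridine, DMAP (cat.), 0 °C to rt, then 60 °C, Ar
Reagents that add atoms: acetic anhydride, CC(=O)OC(C)=O
Why: DMAP-catalysed O-acetylation should convert the four hydroxyls into acetates faster than pyridine can enolise the α-hydroxy ketone, giving 15; base then removes an α-hydrogen and the enolate expels the β-acetate (E1cB) on one side (16) and then on the other (17), and loss of the doubly allylic γ-hydrogen of the cross-conjugated dienone gives phenol 18, which is acetylated to 19. The closest known reaction type is the base-induced aromatisation of peracylated inososes to 1,2,3,5-tetraacyloxybenzenes. No ring is closed by bond formation: the existing six-membered carbocycle becomes aromatic ring E. No stereocentre is created, and the five of 14 are destroyed, so its relative configuration does not matter. The selectivity needed is which oxygens leave: only the two β-acetoxy groups can depart, because the carbonyl sits para to the aryloxy carbon and both α-oxygens stay acetylated, so the enol acetates cannot tautomerise to a 1,2-dione and the aryloxy carbon never lies next to a carbanionic centre.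

Step 13
Reactants: 19 ring E triacetate nona-O-methyl pentamer
Product: 20 CNP0308003.0 (target)
Conditions: BBr3 (1 M in CH2Cl2, excess), CH2Cl2, −78 °C to rt, Ar; then MeOH, 0 to 50 °C
Reagents that add atoms: none
Why: Lewis acid ether cleavage, in which BBr3 coordinates each methoxy oxygen and bromide attacks the methyl carbon while the diaryl ether bonds (sp2 carbon on both sides) stay intact; HBr in methanol formed on quenching removes the borates and the three aryl acetates by transesterification.

Compound list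
1 | 4-bromo-2,6-dimethoxyphenol | COc1cc(Br)cc(OC)c1O | starting material
2 | 2-(benzyloxy)-5-bromo-1,3-dimethoxybenzene | COc1cc(Br)cc(OC)c1OCc1ccccc1 | intermediate
3 | 2,4,6-trimethoxyphenol | COc1cc(OC)c(O)c(OC)c1 | starting material
4 | 2-(benzyloxy)-1,3-dimethoxy-5-(2,4,6-trimethoxyphenoxy)benzene (A–B benzyl ether) | COc1cc(OC)cc(OC)c1Oc1cc(OC)c(OCc2ccccc2)c(OC)c1 | intermediate
5 | 2,6-dimethoxy-4-(2,4,6-trimethoxyphenoxy)phenol (A–B phenol) | COc1cc(OC)cc(OC)c1Oc1cc(OC)c(O)c(OC)c1 | intermediate
6 | 2-(benzyloxy)-5-[2,6-dimethoxy-4-(2,4,6-trimethoxyphenoxy)phenoxy]-1,3-dimethoxybenzene (A–B–C benzyl ether) | COc1cc(OC)cc(OC)c1Oc1cc(OC)c(Oc2cc(OC)c(OCc3ccccc3)c(OC)c2)c(OC)c1 | intermediate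
7 | 4-[2,6-dimethoxy-4-(2,4,6-trimethoxyphenoxy)phenoxy]-2,6-dimethoxyphenol (A–B–C phenol) | COc1cc(OC)cc(OC)c1Oc1cc(OC)c(Oc2cc(OC)c(O)c(OC)c2)c(OC)c1 | intermediate
8 | myo-inositol | O[C@@H]1[C@H](O)[C@H](O)[C@@H](O)[C@H](O)[C@H]1O | starting material
9 | (±)-1,2:4,5-di-O-isopropylidene-myo-inositol | O[C@H]1[C@@H]2OC(C)(C)O[C@H]2[C@H](O)[C@H]2OC(C)(C)O[C@H]21 | intermediate
10 | (±)-1,2:4,5-di-O-isopropylidene-3-O-trifluoromethanesulfonyl-myo-inositol | O=S(=O)(O[C@H]1[C@@H]2OC(C)(C)O[C@H]2[C@H](O)[C@H]2OC(C)(C)O[C@H]21)C(F)(F)F | intermediate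
11 | (±)-3-O-(4-bromo-2,6-dimethoxyphenyl)-1,2:4,5-di-O-isopropylidene cyclitol, C3 inverted (chiro configuration), 6-OH free | COc1cc(Br)cc(OC)c1O[C@@H]1[C@@H]2OC(C)(C)O[C@H]2[C@H](O)[C@H]2OC(C)(C)O[C@H]21 | intermediate
12 | (±)-3-O-(A–D tetramer aryl)-1,2:4,5-di-O-isopropylidene cyclitol, configuration of 11, 6-OH free | COc1cc(OC)cc(OC)c1Oc1cc(OC)c(Oc2cc(OC)c(Oc3cc(OC)c(O[C@@H]4[C@@H]5OC(C)(C)O[C@H]5[C@H](O)[C@H]5OC(C)(C)O[C@H]54)c(OC)c3)c(OC)c2)c(OC)c1 | intermediate
13 | (±)-6-ketone of 12 (diketal inos-6-ose, carbonyl para to the aryloxy carbon) | COc1cc(OC)cc(OC)c1Oc1cc(OC)c(Oc2cc(OC)c(Oc3cc(OC)c(O[C@@H]4[C@@H]5OC(C)(C)O[C@H]5C(=O)[C@H]5OC(C)(C)O[C@H]54)c(OC)c3)c(OC)c2)c(OC)c1 | intermediate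
14 | (±)-4-O-(A–D tetramer aryl)-2,3,5,6-tetrahydroxycyclohexanone (2-, 3-, 6-OH on one face; 4-aryloxy and 5-OH on the other) | O=C1[C@@H](O)[C@@H](O)[C@H](Oc2c(OC)cc(Oc3c(OC)cc(Oc4c(OC)cc(Oc5c(OC)cc(OC)cc5OC)cc4OC)cc3OC)cc2OC)[C@H](O)[C@H]1O | intermediate (key-step precursor)
15 | (±)-2,3,5,6-tetra-O-acetyl derivative of 14 | O=C1[C@@H](OC(C)=O)[C@@H](OC(C)=O)[C@H](Oc2c(OC)cc(Oc3c(OC)cc(Oc4c(OC)cc(Oc5c(OC)cc(OC)cc5OC)cc4OC)cc3OC)cc2OC)[C@H](OC(C)=O)[C@H]1OC(C)=O | intermediate (not isolated)
16 | (±)-2,5,6-triacetoxy-4-aryloxycyclohex-2-enone (first elimination drawn on one side; the other side leads to the same dienone) | O=C1C(OC(C)=O)=C[C@H](Oc2c(OC)cc(Oc3c(OC)cc(Oc4c(OC)cc(Oc5c(OC)cc(OC)cc5OC)cc4OC)cc3OC)cc2OC)[C@H](OC(C)=O)[C@H]1OC(C)=O | intermediate (not isolated)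
17 | 2,6-diacetoxy-4-aryloxycyclohexa-2,5-dienone | O=C1C(OC(C)=O)=CC(Oc2c(OC)cc(Oc3c(OC)cc(Oc4c(OC)cc(Oc5c(OC)cc(OC)cc5OC)cc4OC)cc3OC)cc2OC)C=C1OC(C)=O | intermediate (not isolated)
18 | 2,6-diacetoxy-4-aryloxyphenol (ring E aromatic, middle hydroxyl free) | CC(=O)Oc1cc(Oc2c(OC)cc(Oc3c(OC)cc(Oc4c(OC)cc(Oc5c(OC)cc(OC)cc5OC)cc4OC)cc3OC)cc2OC)cc(OC(C)=O)c1O | intermediate (not isolated)
19 | pentamer with ring E as 3,4,5-triacetoxyphenyl ether, rings A–D as nine methyl ethers | CC(=O)Oc1cc(Oc2c(OC)cc(Oc3c(OC)cc(Oc4c(OC)cc(Oc5c(OC)cc(OC)cc5OC)cc4OC)cc3OC)cc2OC)cc(OC(C)=O)c1OC(C)=O | intermediate (key-step product)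
20 | CNP0308003.0 | Oc1cc(O)c(Oc2cc(O)c(Oc3cc(O)c(Oc4cc(O)c(Oc5cc(O)c(O)c(O)c5)c(O)c4)c(O)c3)c(O)c2)c(O)c1 | target

Total step count: 13. Longest linear sequence: 10 steps (steps 1, 2, 3, 4, 5, 9, 10, 11, 12, 13); the cyclitol branch (steps 6–8) joins at step 9.

Steps most likely to fail

Step 12. The free α-hydroxy ketone may shift its carbonyl to a neighbouring carbon through the enediol before all four hydroxyls are acetylated. The aryloxy carbon would then lie β to a carbonyl and the A–D aryloxide would be lost; the sequence may also stall after one elimination. The fallback never exposes a free α-hydroxy ketone. It sets out from 12: NaH and BnBr in DMF give the 6-O-benzyl ether F1; TFA–H2O removes both acetonides to give the tetrol F2; Ac2O and pyridine give the tetraacetate F3; H2 over Pd/C frees the 6-hydroxyl to give the alcohol F4; Dess–Martin periodinane then gives tetraacetate 15, now isolated. Heating 15 with NaOAc in Ac2O at 100 °C returns to the route at 19.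

Step 8. The aryloxide may attack sulfur of the triflate (returning the alcohol) or act as a base, instead of substituting at the hindered secondary carbon. The fallback sets out from diol 9 and phenol 1 and uses a Mitsunobu etherification (PBu3, 1,1'-(azodicarbonyl)dipiperidine, toluene, rt to 60 °C). The more reactive 3-OH is activated in situ as an alkoxyphosphonium ion and displaced by the phenoxide with inversion, which returns to the route at 11 with no new compound (F0) and bypasses the triflate of step 7.

Step 9. Ligand exchange and reductive elimination at copper may be slow with the doubly ortho-substituted phenoxide and the electron-rich bromide, so hydrodebromination or base-induced erosion of the cyclitol at 90 °C can take over. The fallback makes the aryl–aryl ether before the cyclitol is attached. It sets out from 7: coupling with 2 under the conditions of step 4 gives the A–D tetramer benzyl ether F5; hydrogenolysis (H2, Pd/C) gives the A–D tetramer phenol F6; its cesium salt (Cs2CO3, DMF) displaces triflate 10 and returns to the route at 12.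

Further compounds
F1 | step 12 | (±)-6-O-benzyl ether of 12 | COc1cc(OC)cc(OC)c1Oc1cc(OC)c(Oc2cc(OC)c(Oc3cc(OC)c(O[C@@H]4[C@@H]5OC(C)(C)O[C@H]5[C@H](OCc6ccccc6)[C@H]5OC(C)(C)O[C@H]54)c(OC)c3)c(OC)c2)c(OC)c1
F2 | step 12 | (±)-3-O-(A–D tetramer aryl)-6-O-benzyl cyclitol 1,2,4,5-tetrol (configuration of 12) | c1ccccc1CO[C@@H]1[C@@H](O)[C@@H](O)[C@H](Oc2c(OC)cc(Oc3c(OC)cc(Oc4c(OC)cc(Oc5c(OC)cc(OC)cc5OC)cc4OC)cc3OC)cc2OC)[C@H](O)[C@H]1O
F3 | step 12 | (±)-1,2,4,5-tetra-O-acetyl derivative of F2 | c1ccccc1CO[C@@H]1[C@@H](OC(C)=O)[C@@H](OC(C)=O)[C@H](Oc2c(OC)cc(Oc3c(OC)cc(Oc4c(OC)cc(Oc5c(OC)cc(OC)cc5OC)cc4OC)cc3OC)cc2OC)[C@H](OC(C)=O)[C@H]1OC(C)=O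
F4 | step 12 | (±)-1,2,4,5-tetra-O-acetyl-3-O-(A–D tetramer aryl) cyclitol with free 6-OH | O[C@@H]1[C@@H](OC(C)=O)[C@@H](OC(C)=O)[C@H](Oc2c(OC)cc(Oc3c(OC)cc(Oc4c(OC)cc(Oc5c(OC)cc(OC)cc5OC)cc4OC)cc3OC)cc2OC)[C@H](OC(C)=O)[C@H]1OC(C)=O
F0 | step 8 | none | none
F5 | step 9 | A–D tetramer benzyl ether | COc1cc(OC)cc(OC)c1Oc1cc(OC)c(Oc2cc(OC)c(Oc3cc(OC)c(OCc4ccccc4)c(OC)c3)c(OC)c2)c(OC)c1
F6 | step 9 | A–D tetramer phenol | COc1cc(OC)cc(OC)c1Oc1cc(OC)c(Oc2cc(OC)c(Oc3cc(OC)c(O)c(OC)c3)c(OC)c2)c(OC)c1
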